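**Retrosynthetic overview**

1. Numbering used throughout: C1 and C5 are the ring-fusion CH; C2 (CH2), C3 (=CH) and C4 (C–CH3) complete the five-membered ring; C6 (CHOH), C7 (CH–oxolane), C8, C9 and C10 (C=CH2) complete the seven-membered ring; Ox = (2S,5R)-5-(2-acetoxypropan-2-yl)-2-methyloxolan-2-yl.
2. 24 ⇐ 18 by C2 desulfonylation, shift of the exocyclic alkene to C3=C4, C10–OSi → C10=O → C10=CH2, and C6 desilylation.
3. 18 ⇐ acyclic 17 by one intramolecular Pd–trimethylenemethane (TMM) [3+2] cycloaddition that forms C1–C5 (closing the seven-membered ring) and C2–C3 (closing the five-membered ring). The enabling feature is that C5–C4(CH3)=C3 of the cyclopentene is a 2-methylallyl unit, i.e. a TMM whose third terminus becomes the C4 methyl, while C1–C2, flanked by C10, can be an (E)-vinyl sulfone at the end of the C6–C10 tether.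
4. 17 ⇐ anti-allylboration (C6–C7 bond) of enal 10 with allylboronate 6, then hydroformylation (C10), vinyl addition and sulfone cross-metathesis; 6 ⇐ (S)-linalool 1; 10 ⇐ butynol 7.
5. Ring order: oxolane (step 1), then the seven- and five-membered carbocycles together (step 13).

Key step: step 13

Remark: (S)-(+)-linalool, the L-fructose-derived enantiomer of the Shi ketone and 4,4-diethoxybut-2-yn-1-ol are taken as commercially available; the C10 carbinol epimers (steps 10–16) and the C2 sulfone epimers (step 13) are carried as mixtures because both centres are destroyed later.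

**Route**

Step 1
Reactants: 1 (S)-(+)-linalool
Product: 3 (2R,5S)-furanoid linalool oxide [2-[(2R,5S)-5-ethenyl-5-methyloxolan-2-yl]propan-2-ol; vinyl and carbinol groups cis], via (3S,6S)-6,7-epoxylinalool 2 (not isolated)
Conditions: ent-Shi ketone (0.3 equiv), KHSO5 (Oxone), K2CO3, Bu4NHSO4, MeCN/CH2(OMe)2/aq. Na2B4O7, 0 °C; then CSA (cat.), CH2Cl2, 0 °C
Reagents that add atoms: potassium peroxymonosulfate, [K+].[O-]S(=O)(=O)OO
Why: Shi epoxidation (chiral dioxirane) should oxidise only the electron-rich trisubstituted alkene and set the (6S)-epoxide under catalyst control, and acid-catalysed 5-exo-tet opening by the tertiary hydroxyl should invert C6 to give the oxolane with the (R)-configured carbinol-bearing carbon, the linalool stereocentre staying untouched.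

Step 2
Reactants: 3 (2R,5S)-furanoid linalool oxide
Product: 4 Ox–CH=CH2 [2-[(2R,5S)-5-ethenyl-5-methyloxolan-2-yl]propan-2-yl acetate]
Conditions: Ac2O, Et3N, DMAP (cat.), CH2Cl2, 40 °C
Reagents that add atoms: acetic anhydride, CC(=O)OC(C)=O
Why: DMAP-catalysed acylation of the tertiary alcohol should install the acetate of the target early, where it also serves as the protecting group; no stereocentre is touched.

Step 3
Reactants: 4 Ox–CH=CH2; 5 allylboronic acid pinacol ester
Product: 6 2-[(E)-3-Ox-prop-2-en-1-yl]-4,4,5,5-tetramethyl-1,3,2-dioxaborolane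
Conditions: 5 (3 equiv), second-generation Hoveyda–Grubbs catalyst (H2IMes)Cl2Ru=CH(C6H4-2-OiPr) (5 mol %), CH2Cl2, 40 °C
Reagents that add atoms: none
Why: Olefin cross-metathesis of the hindered vinyl group, which is slow to homodimerise, with excess allylboronate should give the (E)-γ-substituted allylboronate under thermodynamic control.

Step 4
Reactants: 7 4,4-diethoxybut-2-yn-1-ol
Product: 8 (Z)-4,4-diethoxy-2-[(trimethylsilyl)methyl]but-2-en-1-ol
Conditions: Me3SiCH2MgCl (2.5 equiv), CuI (10 mol %), THF/Et2O, 0 °C to rt; aq. NH4Cl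
Reagents that add atoms: (trimethylsilyl)methylmagnesium chloride, C[Si](C)(C)C[Mg]Cl
Why: Copper-catalysed anti-carbomagnesiation of the magnesium propargylic alkoxide should place the silylmethyl group on the alkyne carbon next to the carbinol carbon through a five-membered magnesium chelate, which also fixes the alkene geometry.

Step 5
Reactants: 8 (Z)-4,4-diethoxy-2-[(trimethylsilyl)methyl]but-2-en-1-ol
Product: 9 (Z)-4,4-diethoxy-2-[(trimethylsilyl)methyl]but-2-en-1-yl acetate
Conditions: Ac2O, pyridine, DMAP (cat.), CH2Cl2, 0 °C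
Reagents that add atoms: acetic anhydride, CC(=O)OC(C)=O
Why: Standard acetylation should turn the primary allylic alcohol into the leaving group needed later for π-allyl formation.

Step 6
Reactants: 9 (Z)-4,4-diethoxy-2-[(trimethylsilyl)methyl]but-2-en-1-yl acetate
Product: 10 (Z)-4-oxo-2-[(trimethylsilyl)methyl]but-2-en-1-yl acetate
Conditions: PPTS (cat.), acetone/H2O, rt
Reagents that add atoms: water, O
Why: Mild acid-catalysed hydrolysis of the unsaturated acetal should unmask the enal, whose conjugated, electron-poor allylsilane should resist protodesilylation.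

Step 7
Reactants: 6 (E)-allylboronate; 10 enal
Product: 11 (2Z,4S,5R)-4-hydroxy-5-Ox-2-[(trimethylsilyl)methyl]hepta-2,6-dien-1-yl acetate
Conditions: (R)-TRIP (5 mol %), 4 Å MS, toluene, −30 °C to rt; aq. NaHCO3 work-up
Reagents that add atoms: none
Why: Chiral phosphoric acid-catalysed allylboration through a closed chair transition state should give only 1,2-addition, the (E)-boronate setting the anti C6/C7 relationship and the catalyst directing Re-face attack on the aldehyde, so that both new stereocentres (4S,5R in 11) are set together.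

Step 8
Reactants: 11 allylic alcohol
Product: 12 (2Z,4S,5R)-4-[(tert-butyldimethylsilyl)oxy]-5-Ox-2-[(trimethylsilyl)methyl]hepta-2,6-dien-1-yl acetate
Conditions: TBSOTf, 2,6-lutidine, CH2Cl2, −78 to 0 °C
Reagents that add atoms: tert-butyldimethylsilyl trifluoromethanesulfonate, CC(C)(C)[Si](C)(C)OS(=O)(=O)C(F)(F)F
Why: Buffered silylation of the hindered allylic alcohol should give the bulky C6 ether that steers the key step and survives to the last step.

Step 9
Reactants: 12 silyl ether
Product: 13 (2Z,4S,5R)-4-[(tert-butyldimethylsilyl)oxy]-8-oxo-5-Ox-2-[(trimethylsilyl)methyl]oct-2-en-1-yl acetate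
Conditions: Rh(acac)(CO)2 (1 mol %), Xantphos (2 mol %), CO/H2 (1:1, 10 bar), toluene, 60 °C
Reagents that add atoms: carbon monoxide, [C-]#[O+]
Why: Rhodium-catalysed hydroformylation with a wide-bite-angle diphosphine should be selective for the monosubstituted terminal alkene and for the linear aldehyde, which supplies C10, while the trisubstituted alkene stays inert.

Step 10
Reactants: 13 aldehyde
Product: 14 (2Z,4S,5R,8RS)-4-[(tert-butyldimethylsilyl)oxy]-8-hydroxy-5-Ox-2-[(trimethylsilyl)methyl]deca-2,9-dien-1-yl acetate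
Conditions: CH2=CHMgBr (1.2 equiv), THF, −78 °C; aq. NH4Cl
Reagents that add atoms: vinylmagnesium bromide, C=C[Mg]Br
Why: 1,2-Addition of the vinyl Grignard reagent to the aldehyde at low temperature should outpace attack on the two acetates, and the new carbinol centre (future C10), formed without control, is destroyed in step 17.

Step 11
Reactants: 14 allylic alcohol; 15 phenyl vinyl sulfone
Product: 16 (2Z,4S,5R,8RS,9E)-4-[(tert-butyldimethylsilyl)oxy]-8-hydroxy-5-Ox-10-(phenylsulfonyl)-2-[(trimethylsilyl)methyl]deca-2,9-dien-1-yl acetate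
Conditions: 15 (3 equiv), second-generation Hoveyda–Grubbs catalyst (H2IMes)Cl2Ru=CH(C6H4-2-OiPr) (5 mol %), CH2Cl2, 40 °C
Reagents that add atoms: none
Why: Cross-metathesis of the terminal allylic alcohol with the electron-poor vinyl sulfone should give the (E)-γ-hydroxy vinyl sulfone, the trisubstituted alkene taking no part.

Step 12
Reactants: 16 γ-hydroxy vinyl sulfone
Product: 17 (2Z,4S,5R,8RS,9E)-4-[(tert-butyldimethylsilyl)oxy]-5-Ox-10-(phenylsulfonyl)-8-[(triethylsilyl)oxy]-2-[(trimethylsilyl)methyl]deca-2,9-dien-1-yl acetate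
Conditions: Et3SiCl, imidazole, CH2Cl2, 0 °C
Reagents that add atoms: chlorotriethylsilane, CC[Si](Cl)(CC)CC
Why: Triethylsilyl protection should remove the hydroxyl proton that would quench the palladium-bound carbanion and gives an ether that can later be cleaved beside the C6 silyl ether.

Step 13
Reactants: 17 acyclic TMM precursor
Product: 18 trans-fused 6-[(tert-butyldimethylsilyl)oxy]-4-methylidene-2-(phenylsulfonyl)-10-[(triethylsilyl)oxy]-7-Ox-bicyclo[5.3.0]decane (C1, C5, C6, C7 as in 24; epimers at C2 and C10)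
Conditions: Pd(OAc)2 (10 mol %), P(OiPr)3 (0.6 equiv), THF (0.01 M), reflux
Reagents that add atoms: none
Why: Zerovalent palladium ionises the allylic acetate and the liberated acetate removes the trimethylsilyl group, giving the zwitterionic trimethylenemethane–palladium complex, whose substituted terminus C5 adds to the β-carbon C1 of the (E)-vinyl sulfone before the α-sulfonyl carbanion at C2 closes onto the allyl terminus C3. The closest known reaction type is the intramolecular palladium–trimethylenemethane [3+2] cycloaddition of 2-(silylmethyl)allyl esters tethered to vinyl sulfones, which is known to build methylenecyclopentane-fused seven-membered rings. The seven-membered ring closes by 7-exo-trig conjugate addition and the five-membered ring by allylic alkylation at the near allyl terminus (5-exo with respect to the departing palladium), leaving the third terminus as the exocyclic CH2 on C4. At C5, 1,3-allylic strain holds the C6–H bond in the plane of the complex, the tether delivers the acceptor to the face that carries C7, and the bulky silyloxy group occupies the other face, so that C5–H ends cis to the C6 oxygen. At C1, the staggered approach that puts the small C1–H, not the sulfonyl-bearing C2, between C4 and C6 gives the trans ring fusion. The step needs reaction through C5 and not through the CH2 termini, which the tether and the known preference of alkyl-substituted complexes for the substituted terminus secure, and 1,4-addition at C1, which the sulfone secures; the epimers at C10 and C2 converge in steps 14 and 17.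

Step 14
Reactants: 18 bicyclic sulfone
Product: 19 trans-fused 6-[(tert-butyldimethylsilyl)oxy]-4-methylidene-10-[(triethylsilyl)oxy]-7-Ox-bicyclo[5.3.0]decane (C10 epimers)
Conditions: Na/Hg (6 % sodium amalgam), Na2HPO4, MeOH/THF, −20 °C
Reagents that add atoms: none
Why: Reductive desulfonylation with buffered sodium amalgam (electron transfer, C–S cleavage, protonation) should remove the activating group and with it the C2 stereocentre, while esters, silyl ethers and the isolated alkene stay inert.

Step 15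
Reactants: 19 exocyclic alkene
Product: 20 6-[(tert-butyldimethylsilyl)oxy]-4-methyl-10-[(triethylsilyl)oxy]-7-Ox-bicyclo[5.3.0]dec-3-ene (C10 epimers)
Conditions: Co(salen)Cl (3 mol %; salen = N,N′-bis(3,5-di-tert-butylsalicylidene)-1,2-cyclohexanediamine dianion), PhSiH3 (6 mol %), benzene, rt
Reagents that add atoms: none
Why: Cobalt-hydride hydrogen-atom-transfer isomerisation should deliver H to the exocyclic CH2 and then take hydrogen from the less hindered C3 methylene rather than from the ring-fusion methine C5, giving the trisubstituted C3=C4 alkene, which is a poor acceptor and should not react further.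

Step 16
Reactants: 20 bis-silyl ether
Product: 21 6-[(tert-butyldimethylsilyl)oxy]-4-methyl-7-Ox-bicyclo[5.3.0]dec-3-en-10-ol (C10 epimers)
Conditions: PPTS (cat.), MeOH/CH2Cl2, 0 °C
Reagents that add atoms: none
Why: Mild acidic methanolysis should cleave the more labile triethylsilyl ether selectively, the hindered C6 tert-butyldimethylsilyl ether and the tertiary acetate remaining.

Step 17
Reactants: 21 C10 alcohol
Product: 22 6-[(tert-butyldimethylsilyl)oxy]-4-methyl-7-Ox-bicyclo[5.3.0]dec-3-en-10-one
Conditions: Dess–Martin periodinane, CH2Cl2, 0 °C to rt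
Reagents that add atoms: none
Why: Dess–Martin oxidation should convert both C10 epimers into the single ketone under conditions that leave the α-stereocentre C1 untouched.

Step 18
Reactants: 22 ketone
Product: 23 6-[(tert-butyldimethylsilyl)oxy]-4-methyl-10-methylidene-7-Ox-bicyclo[5.3.0]dec-3-ene
Conditions: Zn, CH2Br2, TiCl4, THF/CH2Cl2, 0 °C to rt
Reagents that add atoms: dibromomethane, BrCBr
Why: Lombardo methylenation with the non-basic zinc–titanium methylene reagent should convert the enolisable, hindered ketone into the exocyclic alkene without epimerising C1 and without touching the acetate.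

Step 19
Reactants: 23 silyl ether
Product: 24 target CNP0302132.4 [(1R,5S,6S,7R)-6-hydroxy-4-methyl-10-methylidene-7-Ox-bicyclo[5.3.0]dec-3-ene]
Conditions: HF·pyridine, pyridine, THF, 0 °C to rt
Reagents that add atoms: none
Why: Fluoride-mediated desilylation should free the C6 hydroxyl, the buffered reagent leaving the tertiary acetate and both alkenes intact.

**Compound list**

1 | (S)-(+)-linalool | C=C[C@@](C)(O)CCC=C(C)C | starting material
2 | (3S,6S)-6,7-epoxylinalool | C=C[C@@](C)(O)CC[C@@H]1OC1(C)C | intermediate (not isolated)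
3 | (2R,5S)-furanoid linalool oxide | C=C[C@]1(C)CC[C@H](C(C)(C)O)O1 | intermediate
4 | Ox–CH=CH2 (linalool oxide acetate) | C=C[C@]1(C)CC[C@H](C(C)(C)OC(C)=O)O1 | intermediate
5 | allylboronic acid pinacol ester | C=CCB1OC(C)(C)C(C)(C)O1 | starting material
6 | 2-[(E)-3-Ox-prop-2-en-1-yl]-4,4,5,5-tetramethyl-1,3,2-dioxaborolane | CC1(C)OB(C/C=C/[C@]2(C)CC[C@H](C(C)(C)OC(C)=O)O2)OC1(C)C | intermediate
7 | 4,4-diethoxybut-2-yn-1-ol | CCOC(OCC)C#CCO | starting material
8 | (Z)-4,4-diethoxy-2-[(trimethylsilyl)methyl]but-2-en-1-ol | CCOC(OCC)/C=C(/CO)C[Si](C)(C)C | intermediate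
9 | (Z)-4,4-diethoxy-2-[(trimethylsilyl)methyl]but-2-en-1-yl acetate | CCOC(OCC)/C=C(/COC(C)=O)C[Si](C)(C)C | intermediate
10 | (Z)-4-oxo-2-[(trimethylsilyl)methyl]but-2-en-1-yl acetate | O=C/C=C(/COC(C)=O)C[Si](C)(C)C | intermediate
11 | (2Z,4S,5R)-4-hydroxy-5-Ox-2-[(trimethylsilyl)methyl]hepta-2,6-dien-1-yl acetate | C=C[C@@H]([C@]1(C)CC[C@H](C(C)(C)OC(C)=O)O1)[C@@H](O)/C=C(/COC(C)=O)C[Si](C)(C)C | intermediate
12 | 4-O-TBS ether of 11 | C=C[C@@H]([C@]1(C)CC[C@H](C(C)(C)OC(C)=O)O1)[C@@H](O[Si](C)(C)C(C)(C)C)/C=C(/COC(C)=O)C[Si](C)(C)C | intermediate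
13 | (2Z,4S,5R)-4-TBSO-8-oxo-5-Ox-2-[(trimethylsilyl)methyl]oct-2-en-1-yl acetate | O=CCC[C@@H]([C@]1(C)CC[C@H](C(C)(C)OC(C)=O)O1)[C@@H](O[Si](C)(C)C(C)(C)C)/C=C(/COC(C)=O)C[Si](C)(C)C | intermediate
14 | (2Z,4S,5R,8RS)-4-TBSO-8-hydroxy-5-Ox-2-[(trimethylsilyl)methyl]deca-2,9-dien-1-yl acetate | C=CC(O)CC[C@@H]([C@]1(C)CC[C@H](C(C)(C)OC(C)=O)O1)[C@@H](O[Si](C)(C)C(C)(C)C)/C=C(/COC(C)=O)C[Si](C)(C)C | intermediate
15 | phenyl vinyl sulfone | C=CS(=O)(=O)c1ccccc1 | starting material
16 | (2Z,4S,5R,8RS,9E)-4-TBSO-8-hydroxy-5-Ox-10-(phenylsulfonyl)-2-[(trimethylsilyl)methyl]deca-2,9-dien-1-yl acetate | O=S(=O)(/C=C/C(O)CC[C@@H]([C@]1(C)CC[C@H](C(C)(C)OC(C)=O)O1)[C@@H](O[Si](C)(C)C(C)(C)C)/C=C(/COC(C)=O)C[Si](C)(C)C)c1ccccc1 | intermediate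
17 | 8-O-TES ether of 16 | O=S(=O)(/C=C/C(O[Si](CC)(CC)CC)CC[C@@H]([C@]1(C)CC[C@H](C(C)(C)OC(C)=O)O1)[C@@H](O[Si](C)(C)C(C)(C)C)/C=C(/COC(C)=O)C[Si](C)(C)C)c1ccccc1 | intermediate
18 | trans-fused 6-TBSO-4-methylidene-2-(phenylsulfonyl)-10-TESO-7-Ox-bicyclo[5.3.0]decane (C2, C10 epimers) | CC[Si](CC)(CC)OC1CC[C@@H]([C@]3(C)CC[C@H](C(C)(C)OC(C)=O)O3)[C@@H](O[Si](C)(C)C(C)(C)C)[C@@H]2C(=C)CC(S(=O)(=O)c4ccccc4)[C@@H]12 | intermediate
19 | trans-fused 6-TBSO-4-methylidene-10-TESO-7-Ox-bicyclo[5.3.0]decane (C10 epimers) | CC[Si](CC)(CC)OC1CC[C@@H]([C@]3(C)CC[C@H](C(C)(C)OC(C)=O)O3)[C@@H](O[Si](C)(C)C(C)(C)C)[C@@H]2C(=C)CC[C@@H]12 | intermediate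
20 | 6-TBSO-4-methyl-10-TESO-7-Ox-bicyclo[5.3.0]dec-3-ene (C10 epimers) | CC[Si](CC)(CC)OC1CC[C@@H]([C@]3(C)CC[C@H](C(C)(C)OC(C)=O)O3)[C@@H](O[Si](C)(C)C(C)(C)C)[C@@H]2C(C)=CC[C@@H]12 | intermediate
21 | 6-TBSO-4-methyl-7-Ox-bicyclo[5.3.0]dec-3-en-10-ol (C10 epimers) | OC1CC[C@@H]([C@]3(C)CC[C@H](C(C)(C)OC(C)=O)O3)[C@@H](O[Si](C)(C)C(C)(C)C)[C@@H]2C(C)=CC[C@@H]12 | intermediate
22 | 6-TBSO-4-methyl-7-Ox-bicyclo[5.3.0]dec-3-en-10-one | O=C1CC[C@@H]([C@]3(C)CC[C@H](C(C)(C)OC(C)=O)O3)[C@@H](O[Si](C)(C)C(C)(C)C)[C@@H]2C(C)=CC[C@@H]12 | intermediate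
23 | 6-TBSO-4-methyl-10-methylidene-7-Ox-bicyclo[5.3.0]dec-3-ene | C=C1CC[C@@H]([C@]3(C)CC[C@H](C(C)(C)OC(C)=O)O3)[C@@H](O[Si](C)(C)C(C)(C)C)[C@@H]2C(C)=CC[C@@H]12 | intermediate
24 | CNP0302132.4, (1R,5S,6S,7R)-6-hydroxy-4-methyl-10-methylidene-7-Ox-bicyclo[5.3.0]dec-3-ene | C=C1CC[C@@H]([C@]2(C)CC[C@H](C(C)(C)OC(C)=O)O2)[C@@H](O)[C@@H]2C(C)=CC[C@@H]12 | target

**Step count and risks**

Total step count: 19. Longest linear sequence: 16 (steps 1–3 and 7–19, from 1).

Steps most likely to fail:

- Step 13. The flexible seven-membered transition state of the Michael ring closure may follow the other staggered approach and give the cis ring fusion (C1 epimer). Fallback: control would be moved from kinetic to thermodynamic. Setting out from 17, the cis-fused cycloadduct F1 would be carried through the conditions of steps 14 to 17 via the cis-fused exocyclic alkene F2, the cis-fused trisubstituted alkene F3 and the cis-fused C10 alcohol F4 to the cis-fused ketone F5, in which C1 is α to the carbonyl. Equilibration (DBU, toluene, rt to 60 °C) should then favour the trans-fused ketone, and the route is rejoined at 22.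

- Step 15. Hydrogen abstraction from the tertiary C4 radical may also occur at the ring-fusion C5–H, moving the double bond to C4=C5. Fallback: setting out from 19, ozonolysis (O3, CH2Cl2/MeOH, −78 °C; Me2S) would give the cyclopentanone F6. Kinetic deprotonation at the C3 methylene (KHMDS, THF, −78 °C) and trapping with PhNTf2 would give the C3=C4 enol triflate F7. Negishi coupling (MeZnCl, Pd(PPh3)4, THF) would then place the methyl group on C4 and return to the route at 20.

- Step 7. The facial preference imposed by the catalyst may oppose that of the quaternary oxolane centre next to the reacting γ-carbon, so that diastereofacial control erodes. Fallback: setting out from 4, cross-metathesis with allyl bromide (second-generation Hoveyda–Grubbs catalyst) would give the (E)-allylic bromide F8. Its Nozaki–Hiyama allylation of enal 10 (CrCl2, THF, with a chiral sulfonamide ligand if needed) would return to the route at 11, the anti relationship arising from the chair transition state of the allylchromium reagent.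

**Further compounds**

F1 | step 13 | cis-fused C1 epimer of 18 | CC[Si](CC)(CC)OC1CC[C@@H]([C@]3(C)CC[C@H](C(C)(C)OC(C)=O)O3)[C@@H](O[Si](C)(C)C(C)(C)C)[C@@H]2C(=C)CC(S(=O)(=O)c4ccccc4)[C@H]12
F2 | step 13 | cis-fused C1 epimer of 19 | CC[Si](CC)(CC)OC1CC[C@@H]([C@]3(C)CC[C@H](C(C)(C)OC(C)=O)O3)[C@@H](O[Si](C)(C)C(C)(C)C)[C@@H]2C(=C)CC[C@H]12
F3 | step 13 | cis-fused C1 epimer of 20 | CC[Si](CC)(CC)OC1CC[C@@H]([C@]3(C)CC[C@H](C(C)(C)OC(C)=O)O3)[C@@H](O[Si](C)(C)C(C)(C)C)[C@@H]2C(C)=CC[C@H]12
F4 | step 13 | cis-fused C1 epimer of 21 | OC1CC[C@@H]([C@]3(C)CC[C@H](C(C)(C)OC(C)=O)O3)[C@@H](O[Si](C)(C)C(C)(C)C)[C@@H]2C(C)=CC[C@H]12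
F5 | step 13 | cis-fused C1 epimer of 22 | O=C1CC[C@@H]([C@]3(C)CC[C@H](C(C)(C)OC(C)=O)O3)[C@@H](O[Si](C)(C)C(C)(C)C)[C@@H]2C(C)=CC[C@H]12
F6 | step 15 | 6-TBSO-10-TESO-7-Ox-bicyclo[5.3.0]decan-4-one | CC[Si](CC)(CC)OC1CC[C@@H]([C@]3(C)CC[C@H](C(C)(C)OC(C)=O)O3)[C@@H](O[Si](C)(C)C(C)(C)C)[C@@H]2C(=O)CC[C@@H]12
F7 | step 15 | 6-TBSO-10-TESO-7-Ox-bicyclo[5.3.0]dec-3-en-4-yl trifluoromethanesulfonate | CC[Si](CC)(CC)OC1CC[C@@H]([C@]3(C)CC[C@H](C(C)(C)OC(C)=O)O3)[C@@H](O[Si](C)(C)C(C)(C)C)[C@@H]2C(OS(=O)(=O)C(F)(F)F)=CC[C@@H]12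
F8 | step 7 | (E)-3-Ox-prop-2-en-1-yl bromide | BrC/C=C/[C@]1(C)CC[C@H](C(C)(C)OC(C)=O)O1
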